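At late times Friday's flask shows target flat at 31.4 %, the mean of the readings from 360 min to 1500 min, and the question is what that level is.

| setting | Friday's | Monday's | flask |
|---|---|---|---|
| solid substrate | 0.050 M | 0.050 M | 0.050 M |
| solid reagent | 2 equiv | 1.3 equiv | 2.00 equiv |
| temperature | 100 °C | 106 °C | 100 °C |
| remark | the very flask that is asked about, followed so far | run made earlier |  |
| time |  |  | 25 h |

| run | time / min | target / % |
|---|---|---|
| Friday's | 120 | 16.2 |
| Friday's | 360 | 31.9 |
| Friday's | 720 | 31.5 |
| Friday's | 1200 | 30.9 |
| Friday's | 1500 | 31.3 |
| Monday's | 12.0 | 1.9 |
| Monday's | 25.0 | 3.3 |
| Monday's | 30.0 | 4.0 |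
| Monday's | 50.0 | 7.2 |
| Monday's | 60.0 | 8.8 |

(each reading ± 0.3 percentage points)

- blue: change nothing and wait 8.0 h more
- red: at 25 h take out 90 % of the target then present, then wait 8.0 h
- green: at 25 h raise the temperature by 20 K, then wait 8.0 h

- solid, in amounts per volume of the solution: solid substrate, solid reagent
- what is taken out of target is counted as made
- the numbers in the tables scatter with a standard deviation of 0.3 percentage points
- at the start none of the solid substrate is in solution
- at the start none of the solid reagent is in solution

- target, in percent of the solid substrate first charged, at 25 h
- the option that brings most further target ("none" if no option brings more than 2 percentage points) (blue / red / green / none)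
- target present, with what was taken out counted in, in percent of the solid substrate first charged, after red
- target present, with what was taken out counted in, in percent of the solid substrate first charged, after green

The reckoning here reads the flat level as a share of the whole charge. Solid substrate is taken as fully turned, and the turned material as shared between target and one unseen form that exchange both ways. At rest the two flows are equal, so time drops out of their ratio. Call c(unseen form)/c(target) at rest the split, the equilibrium constant of that exchange: 2.18.

So this reckoning puts target at 25 h at 31.4 %, and it adds nothing for blue. Red removes 28.3 % of the charge, and the remaining 71.7 % splits again by the same ratio. The flat level was reached within 360 min, shorter than 8.0 h, so the new split should be reached in time. Red then totals 50.8 %, a gain of 19 percentage points. Monday's readings end still rising at 8.8 %, so the split is read at one temperature and green stays open.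

The forecast gave 31.4 %, red as best, 59.6 % after red, which is more than the 50.8 % reckoned here, and 34 % after green, reading the stop as “a reversible equilibrium at fixed target concentration”.

The flask gives 31.2 %, and green is best. Blue brings 0 points, red 19 points and green 23 points. Red ends at 50.6 %, against 50.8 % reckoned. Green ends at 54.0 %, which reads as a split of 0.852, lower than before.

    solid substrate ⇌ dissolved substrate, rate k1*(cs1 - [dissolved substrate]) while solid is left; crystals form when [dissolved substrate] > cs1 (solubility = 34.0 mM, k = 0.0500 min⁻¹)
    dissolved substrate + partner → target (k = 120 L mol⁻¹ min⁻¹, Ea = 66.0 kJ mol⁻¹)
    partner → side product (k = 0.740 min⁻¹, Ea = 98.0 kJ mol⁻¹)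
    solid reagent ⇌ partner, rate k4*(cs4 - [partner]) while solid is left; crystals form when [partner] > cs4 (solubility = 3.60 mM, k = 0.0750 min⁻¹)
    target ⇌ isomer of the product (K = 2.20, k = 0.350 min⁻¹, Ea = 100 kJ mol⁻¹, ΔH = −58.0 kJ mol⁻¹)
    (constants at 100 °C)

At 150 min the flask still held 60.4 % of its solid reagent and dissolved substrate stood at 38.1 %, while isomer of the product (42.0 %) and target (19.9 %) already stood at a ratio of 2.11. By 750 min solid reagent stood at 0 % and dissolved substrate at 0.0461 %, with target at 31.2 % and isomer of the product at 68.7 %, and target still reads 31.2 % at 15000 min.

The neighbour with 0.500 equiv of solid reagent stays at 100 °C and at 25 h still holds 61 % of its charged solid substrate, all of it as dissolved substrate, so the split on the turned rest gives target 12.1 % of the charge. The computed neighbour gives 12.1 %.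

(The numbers in the tables are calculated for substances that don't exist; the scatter is artificial.)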